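**Strategy.** The route rests on cutting ring C of the middle flavan unit across O1–C2 and C3–C4. An ortho-quinone methide spanning O1, C8a, C4a and C4 of ring A of that unit, already carrying the epicatechin unit on C8 and the catechin unit on C4, takes up an (E)-2-arylvinyl acetate in one acid-catalysed [4+2] step. This closes the pyran ring, forms two skeletal bonds and sets C2, C3 and C4 (2,4-cis, O3 trans to both). The precursor is an ortho-hydroxy diaryl carbinol with a single free phenol, made from a formylphloroglucinol adduct of epicatechin and 8-lithiated catechin; the acyl side chain is attached last.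

Key step: step 11

Remarks on the chemistry and assumptions
- Structure check: the target reads as epicatechin-(4β→8)-catechin-(4α→8)-catechin with an (S)-1-hydroxy-6-oxocyclohex-2-ene-1-carbonyl group on O3 of the terminal unit. The top unit is 2,3-cis-3,4-trans, the middle unit 2,3-trans-3,4-trans with C2 and C4 cis, the terminal unit (2R,3S). The structures of the key-step precursor (13) and product (19) agree with this reading and needed no correction.
- Precursor design: the phenol that becomes O1 is defined by using 2,4,6-trihydroxybenzaldehyde as the C4 nucleophile. In adduct 5 the hydroxyl between the formyl and flavanyl groups is chelated and flanked on both sides, so a plain bis-silylation should leave only this oxygen free.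
- Carbinol 13 is used as the mixture of epimers at the carbinol carbon; that centre becomes sp2 in the quinone methide.
- The phosphoric acid enantiomer is chosen to match the substrate bias and deliver 19.
- The (E)-enol acetate is made stereospecifically from an (E)-alkenyl boronate, since direct enol acetylation of an arylacetaldehyde is expected to give E/Z mixtures.
- Abbreviations: TBS = tert-butyldimethylsilyl; TES = triethylsilyl; Bpin = 4,4,5,5-tetramethyl-1,3,2-dioxaborolan-2-yl; TRIP = 3,3′-bis(2,4,6-triisopropylphenyl)-1,1′-binaphthyl-2,2′-diyl hydrogen phosphate.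

**Route**

Step 1
Reactants: 1 (−)-epicatechin
Product: 2 3,5,7,3′,4′-pentakis-O-TBS-(−)-epicatechin
Conditions: TBSCl (7 equiv), imidazole (14 equiv), DMAP (0.2 equiv), DMF, 45 °C
Reagents that add atoms: tert-butyldimethylsilyl chloride, CC(C)(C)[Si](C)(C)Cl
Why: Corey silylation (TBSCl–imidazole) caps the four phenols and, on warming, the secondary alcohol; no stereocentre is touched.

Step 2
Reactants: 2 3,5,7,3′,4′-pentakis-O-TBS-(−)-epicatechin
Product: 3 4β-(2-ethoxyethoxy)-3,5,7,3′,4′-pentakis-O-TBS-epicatechin (2,3-cis-3,4-trans)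
Conditions: DDQ (1.5 equiv), 2-ethoxyethanol (6 equiv), CH2Cl2, rt
Reagents that add atoms: 2-ethoxyethanol, CCOCCO
Why: Benzylic C–H oxidation by hydride abstraction with DDQ gives the ring-A-stabilised C4 cation, which the alcohol traps anti to the axial C3 silyloxy group (4β); this centre is ionised again in step 3.

Step 3
Reactants: 3 4β-(2-ethoxyethoxy)-penta-O-TBS-epicatechin; 4 2,4,6-trihydroxybenzaldehyde
Product: 5 2,4,6-trihydroxy-3-(penta-O-TBS-epicatechin-4β-yl)benzaldehyde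
Conditions: 4 (4 equiv), Sc(OTf)3 (10 mol %), THF–CH2Cl2 (1:3), −20 → 0 °C
Reagents that add atoms: none
Why: Lewis-acid-catalysed Friedel–Crafts alkylation, in which the C4 cation is captured by one of the two equivalent free ring carbons of the formylphloroglucinol from the face opposite the C3 silyloxy group, setting the 4β (3,4-trans) centre as in known C4 arylations of 2,3-cis-flavans and acid-catalysed C-alkylations of acylphloroglucinols.

Step 4
Reactants: 5 2,4,6-trihydroxy-3-(penta-O-TBS-epicatechin-4β-yl)benzaldehyde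
Product: 6 2-hydroxy-4,6-bis(TBS-oxy)-3-(penta-O-TBS-epicatechin-4β-yl)benzaldehyde
Conditions: TBSCl (2.3 equiv), imidazole (5 equiv), DMF, 0 °C → rt
Reagents that add atoms: tert-butyldimethylsilyl chloride, CC(C)(C)[Si](C)(C)Cl
Why: Regioselective Corey silylation: the hydroxyl para to the formyl group and the less hindered ortho hydroxyl react, whereas the hydroxyl between the formyl and flavanyl groups is chelated to the carbonyl and flanked on both sides, so it stays free and defines the later O1.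

Step 5
Reactants: 7 (+)-catechin
Product: 9 3-O-TES-5,7,3′,4′-tetrakis-O-TBS-(+)-catechin, via tetra-O-TBS-catechin 8 (not isolated)
Conditions: TBSCl (4.3 equiv), imidazole (10 equiv), DMF, 0 °C → rt; then TESCl (1.5 equiv), rt
Reagents that add atoms: tert-butyldimethylsilyl chloride, CC(C)(C)[Si](C)(C)Cl; triethylsilyl chloride, CC[Si](Cl)(CC)CC
Why: Chemoselective Corey silylation in one pot: phenols react far faster than the secondary C3 hydroxyl with TBSCl, and the smaller TESCl then caps O3 as a handle that can be removed later beside TBS ethers.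

Step 6
Reactants: 9 3-O-TES-5,7,3′,4′-tetrakis-O-TBS-(+)-catechin
Product: 10 8-bromo-3-O-TES-5,7,3′,4′-tetrakis-O-TBS-(+)-catechin
Conditions: NBS (1.05 equiv), CH2Cl2, −78 → −20 °C
Reagents that add atoms: N-bromosuccinimide, O=C1CCC(=O)N1Br
Why: Electrophilic aromatic bromination goes to C8, the ring A position flanked by the pyran oxygen and only one silyloxy group, in line with the 8-selective halogenation of protected catechins.

Step 7
Reactants: 10 8-bromo-3-O-TES-tetra-O-TBS-catechin; 6 2-hydroxy-4,6-bis(TBS-oxy)-3-(penta-O-TBS-epicatechin-4β-yl)benzaldehyde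
Product: 13 ortho-hydroxy diaryl carbinol joining C8 of the terminal catechin unit to ring A of the future middle unit (both epimers at the carbinol carbon), via aryllithium 11 (not isolated), via sodium phenoxide 12 (not isolated)
Conditions: 10 (1.3 equiv), t-BuLi (2.6 equiv), Et2O, −78 °C, 10 min; then 6 pre-treated with NaH (1.05 equiv, THF, 0 °C), −78 → −40 °C; aq. NH4Cl
Reagents that add atoms: none
Why: Bromine–lithium exchange followed by 1,2-addition of the aryllithium to the aldehyde, whose phenol is masked as the sodium phenoxide so that it does not quench the organolithium; the carbinol centre forms without control, which is harmless because it is lost in step 11.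

Step 8
Reactants: 14 3,4-dihydroxybenzaldehyde
Product: 15 3,4-bis(TBS-oxy)benzaldehyde
Conditions: TBSCl (2.4 equiv), imidazole (5 equiv), DMF, rt
Reagents that add atoms: tert-butyldimethylsilyl chloride, CC(C)(C)[Si](C)(C)Cl
Why: Corey silylation of the catechol; no stereochemistry involved.

Step 9
Reactants: 15 3,4-bis(TBS-oxy)benzaldehyde
Product: 16 (E)-2-[3,4-bis(TBS-oxy)phenyl]ethenyl-Bpin
Conditions: CH2(Bpin)2 (1.2 equiv), lithium 2,2,6,6-tetramethylpiperidide (1.2 equiv), THF, 0 °C, 5 min; then 15, −78 °C → rt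
Reagents that add atoms: bis(pinacolatoboryl)methane, CC1(C)OB(CB2OC(C)(C)C(C)(C)O2)OC1(C)C
Why: Boron–Wittig olefination: the α-boryl carbanion adds to the aldehyde and syn elimination of the boron–oxygen pair from the adduct should give the (E)-alkenyl boronate.

Step 10
Reactants: 16 (E)-2-[3,4-bis(TBS-oxy)phenyl]ethenyl-Bpin
Product: 17 (E)-2-[3,4-bis(TBS-oxy)phenyl]ethenyl acetate
Conditions: Cu(OAc)2 (2.2 equiv), Et3N (4 equiv), 4 Å MS, MeCN, rt, N2
Reagents that add atoms: Cu(OAc)2, CC(=O)[O-].CC(=O)[O-].[Cu+2]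
Why: Chan–Lam-type oxidative C–O coupling: transmetalation of the alkenyl boronate to divalent copper acetate and reductive elimination both proceed with retention, so the (E) geometry is carried into the enol acetate.

Step 11
Reactants: 13 ortho-hydroxy diaryl carbinol (epimer mixture); 17 (E)-2-[3,4-bis(TBS-oxy)phenyl]ethenyl acetate
Product: 19 silylated trimer epicatechin-(4β→8)-catechin-(4α→8)-catechin carrying acetate on O3 of the middle unit plus TES on O3 of the terminal unit, via ortho-quinone methide 18 (not isolated)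
Conditions: 17 (3 equiv), TRIP (10 mol %; the antipode that gives 19), 5 Å MS, toluene, −20 °C → rt
Reagents that add atoms: none
Why: Proposed new method: the phosphoric acid protonates the benzylic hydroxyl of 13, water leaves with help from the single free ortho phenol, and the (E)-ortho-quinone methide 18 (oxa-diene O1=C8a–C4a=C4 of ring A of the middle unit) stays hydrogen-bonded to the chiral phosphate while 17 adds in an asynchronous inverse-demand hetero-Diels–Alder reaction, the C3–C4 bond leading and the positive charge building up at benzylic C2 being quenched by O1. The closest known reaction type is the Brønsted-acid-catalysed [4+2] cycloaddition of ortho-quinone methides generated in situ from ortho-hydroxybenzhydrols with styrenes, which gives 2,4-cis-diarylchromans; an enol ester as the styrene partner is the untested element. Ring C of the middle unit is closed by this intermolecular [4+2] cycloaddition, both ring bonds (O1–C2 and C3–C4) arising in the same operation. C4 and C2 become cis because the catechol ring of 17 lies endo under the quinone methide whose C4 aryl group points outward, C3 becomes trans to both because the (E) geometry of 17 is transferred suprafacially (all three substituents equatorial), and the absolute sense is set by the phosphate that shields one face of 18, assisted by the flavanyl group on C8 next to O1. The step needs regioselectivity (C3 to C4 and C2 to O1), secured by the para-silyloxyphenyl group, which stabilises positive charge at C2 better than the cross-conjugated acetoxy oxygen does at C3, and chemoselectivity, secured by the fact that 13 has only one free phenol, so only the 4→8 constitution can arise.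

Step 12
Reactants: 19 silylated trimer with acetate on O3 of the middle unit
Product: 20 silylated trimer with free 3-OH on the middle unit (TES on O3 of the terminal unit)
Conditions: iBu2AlH (3 equiv), CH2Cl2, −78 °C; aq. potassium sodium tartrate
Reagents that add atoms: none
Why: Reductive cleavage of the acetate with iBu2AlH at low temperature (ester reduction) avoids the basic methanolysis that would strip aryl silyl ethers; C3 is untouched.

Step 13
Reactants: 20 silylated trimer with free 3-OH on the middle unit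
Product: 21 silylated trimer with TBS on O3 of the middle unit plus TES on O3 of the terminal unit
Conditions: TBSOTf (4 equiv), 2,6-lutidine (6 equiv), CH2Cl2, 0 °C → rt
Reagents that add atoms: tert-butyldimethylsilyl triflate, CC(C)(C)[Si](C)(C)OS(=O)(=O)C(F)(F)F
Why: Silylation of the hindered secondary alcohol with the silyl triflate and a hindered base gives an O3 group that differs in lability from the TES ether on the terminal unit.

Step 14
Reactants: 21 silylated trimer with TES on O3 of the terminal unit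
Product: 22 silylated trimer with free 3-OH on the terminal unit only
Conditions: PPTS (0.3 equiv), MeOH–CH2Cl2 (1:3), 0 °C → rt
Reagents that add atoms: none
Why: Acid-catalysed methanolysis (selective silyl ether solvolysis) removes the secondary TES ether far faster than secondary or aryl TBS ethers, freeing only O3 of the terminal unit.

Step 15
Reactants: 23 methyl 2-methoxybenzoate
Product: 24 methyl 2-methoxycyclohexa-2,5-diene-1-carboxylate
Conditions: K (2.3 equiv), NH3(l)–THF, t-BuOH (1.0 equiv), −78 °C; then solid NH4Cl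
Reagents that add atoms: none
Why: Birch reduction: the ester-stabilised pentadienyl anion is protonated at the ipso carbon, giving the 1,4-dihydro isomer with the enol ether intact.

Step 16
Reactants: 24 methyl 2-methoxycyclohexa-2,5-diene-1-carboxylate
Product: 26 racemic methyl 1-hydroxy-2-methoxycyclohexa-2,5-diene-1-carboxylate, via potassium dienolate 25 (not isolated)
Conditions: KN(SiMe3)2 (1.1 equiv), THF, −78 °C; then trans-2-(phenylsulfonyl)-3-phenyloxaziridine (1.3 equiv), −78 °C; aq. NH4Cl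
Reagents that add atoms: trans-2-(phenylsulfonyl)-3-phenyloxaziridine, O=S(=O)(c1ccccc1)N1OC1c1ccccc1
Why: Davis enolate oxidation: the cross-conjugated dienolate is hydroxylated at the α-carbon, as in the α-alkylation of Birch-derived ester enolates; the quaternary centre forms as the racemate.

Step 17
Reactants: 26 racemic methyl 1-hydroxy-2-methoxycyclohexa-2,5-diene-1-carboxylate
Product: 27 methyl (S)-1-hydroxy-2-methoxycyclohexa-2,5-diene-1-carboxylate
Conditions: preparative SFC, amylose tris(3,5-dimethylphenylcarbamate) stationary phase, CO2–MeOH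
Reagents that add atoms: none
Why: Physical resolution of enantiomers on a polysaccharide chiral stationary phase; no centre is formed, and the (S) antipode is to be identified by X-ray analysis of a crystalline heavy-atom derivative.

Step 18
Reactants: 27 methyl (S)-1-hydroxy-2-methoxycyclohexa-2,5-diene-1-carboxylate
Product: 28 (S)-1-hydroxy-2-methoxycyclohexa-2,5-diene-1-carboxylic acid
Conditions: LiOH·H2O (3 equiv), THF–MeOH–H2O, 0 °C → rt; 1 M HCl to pH 4 at 0 °C under EtOAc, extracted at once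
Reagents that add atoms: lithium hydroxide, [Li+].[OH-]
Why: Saponification of the methyl ester; the quaternary α-carbon cannot epimerise, the enol ether is stable to base, and the acid is liberated cold at pH 4 to spare the enol ether.

Step 19
Reactants: 28 (S)-1-hydroxy-2-methoxycyclohexa-2,5-diene-1-carboxylic acid
Product: 30 (S)-2-methoxy-1-(triethylsilyloxy)cyclohexa-2,5-diene-1-carboxylic acid, via silyl ester 29 (not isolated)
Conditions: TESOTf (2.3 equiv), 2,6-lutidine (4 equiv), CH2Cl2, −78 → 0 °C; then THF–MeOH–H2O, rt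
Reagents that add atoms: triethylsilyl triflate, CC[Si](CC)(CC)OS(=O)(=O)C(F)(F)F
Why: Bis-silylation with the silyl triflate followed by hydrolysis of the labile silyl ester leaves the tertiary hydroxyl masked, which prevents self-acylation in the coupling.

Step 20
Reactants: 22 silylated trimer with free 3-OH on the terminal unit; 30 (S)-2-methoxy-1-(triethylsilyloxy)cyclohexa-2,5-diene-1-carboxylic acid
Product: 31 silylated trimer acylated on O3 of the terminal unit by the (S)-2-methoxy-1-(triethylsilyloxy)cyclohexa-2,5-diene-1-carbonyl group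
Conditions: 30 (3 equiv), DCC (3.5 equiv), DMAP (1 equiv), CH2Cl2, 0 °C → rt
Reagents that add atoms: none
Why: Steglich esterification through the acylpyridinium ion, a method that couples quaternary α-alkoxy acids to hindered secondary alcohols; O-acylation retains the C3 configuration and the acid has no epimerisable centre.

Step 21
Reactants: 31 silylated trimer with the enol ether ester on O3 of the terminal unit
Product: 32 silylated trimer with the (S)-6-oxo-1-(triethylsilyloxy)cyclohex-2-ene-1-carbonyl group on O3 of the terminal unit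
Conditions: oxalic acid (0.2 M), THF–H2O (4:1), 0 °C → rt
Reagents that add atoms: water, O
Why: Acid-catalysed enol ether hydrolysis unveils the β-keto ester; the remaining ring alkene cannot move into conjugation through the quaternary carbon, and dilute oxalic acid should leave TBS ethers and interflavan bonds intact.

Step 22
Reactants: 32 silylated trimer keto ester
Product: 33 CNP0159807.2, epicatechin-(4β→8)-catechin-(4α→8)-catechin 3-O-[(S)-1-hydroxy-6-oxocyclohex-2-ene-1-carboxylate] on the terminal unit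
Conditions: HF·pyridine (excess), pyridine, THF, 0 °C → rt, polypropylene flask, Ar; quench Me3SiOMe; Sephadex LH-20 (MeOH)
Reagents that add atoms: none
Why: Global desilylation by fluoride under buffered acidic conditions cleaves all Si–O bonds while the base-sensitive α-hydroxy β-keto ester and the interflavan bonds should persist; no stereocentre is affected.

**Compound list**

1 | (−)-epicatechin, (2R,3R) | O[C@@H]1Cc2c(O)cc(O)cc2O[C@@H]1c1ccc(O)c(O)c1 | starting material
2 | 3,5,7,3′,4′-pentakis-O-TBS-(−)-epicatechin | CC(C)(C)[Si](C)(C)O[C@@H]1Cc2c(O[Si](C)(C)C(C)(C)C)cc(O[Si](C)(C)C(C)(C)C)cc2O[C@@H]1c1ccc(O[Si](C)(C)C(C)(C)C)c(O[Si](C)(C)C(C)(C)C)c1 | intermediate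
3 | 4β-(2-ethoxyethoxy)-penta-O-TBS-epicatechin (2,3-cis-3,4-trans) | CCOCCO[C@H]1c2c(O[Si](C)(C)C(C)(C)C)cc(O[Si](C)(C)C(C)(C)C)cc2O[C@H](c2ccc(O[Si](C)(C)C(C)(C)C)c(O[Si](C)(C)C(C)(C)C)c2)[C@@H]1O[Si](C)(C)C(C)(C)C | intermediate
4 | 2,4,6-trihydroxybenzaldehyde | O=Cc1c(O)cc(O)cc1O | starting material
5 | 2,4,6-trihydroxy-3-(penta-O-TBS-epicatechin-4β-yl)benzaldehyde | O=Cc1c(O)cc(O)c([C@H]2c3c(O[Si](C)(C)C(C)(C)C)cc(O[Si](C)(C)C(C)(C)C)cc3O[C@H](c3ccc(O[Si](C)(C)C(C)(C)C)c(O[Si](C)(C)C(C)(C)C)c3)[C@@H]2O[Si](C)(C)C(C)(C)C)c1O | intermediate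
6 | 2-hydroxy-4,6-bis(TBS-oxy)-3-(penta-O-TBS-epicatechin-4β-yl)benzaldehyde | O=Cc1c(O[Si](C)(C)C(C)(C)C)cc(O[Si](C)(C)C(C)(C)C)c([C@H]2c3c(O[Si](C)(C)C(C)(C)C)cc(O[Si](C)(C)C(C)(C)C)cc3O[C@H](c3ccc(O[Si](C)(C)C(C)(C)C)c(O[Si](C)(C)C(C)(C)C)c3)[C@@H]2O[Si](C)(C)C(C)(C)C)c1O | intermediate
7 | (+)-catechin, (2R,3S) | O[C@H]1Cc2c(O)cc(O)cc2O[C@@H]1c1ccc(O)c(O)c1 | starting material
8 | 5,7,3′,4′-tetrakis-O-TBS-(+)-catechin (3-OH free) | O[C@H]1Cc2c(O[Si](C)(C)C(C)(C)C)cc(O[Si](C)(C)C(C)(C)C)cc2O[C@@H]1c1ccc(O[Si](C)(C)C(C)(C)C)c(O[Si](C)(C)C(C)(C)C)c1 | intermediate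
9 | 3-O-TES-5,7,3′,4′-tetrakis-O-TBS-(+)-catechin | CC[Si](CC)(CC)O[C@H]1Cc2c(O[Si](C)(C)C(C)(C)C)cc(O[Si](C)(C)C(C)(C)C)cc2O[C@@H]1c1ccc(O[Si](C)(C)C(C)(C)C)c(O[Si](C)(C)C(C)(C)C)c1 | intermediate
10 | 8-bromo derivative of 9 | CC[Si](CC)(CC)O[C@H]1Cc2c(O[Si](C)(C)C(C)(C)C)cc(O[Si](C)(C)C(C)(C)C)c(Br)c2O[C@@H]1c1ccc(O[Si](C)(C)C(C)(C)C)c(O[Si](C)(C)C(C)(C)C)c1 | intermediate
11 | 8-lithio derivative of 9 | CC[Si](CC)(CC)O[C@H]1Cc2c(O[Si](C)(C)C(C)(C)C)cc(O[Si](C)(C)C(C)(C)C)c([Li])c2O[C@@H]1c1ccc(O[Si](C)(C)C(C)(C)C)c(O[Si](C)(C)C(C)(C)C)c1 | intermediate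
12 | sodium phenoxide of 6 | [Na+].O=Cc1c(O[Si](C)(C)C(C)(C)C)cc(O[Si](C)(C)C(C)(C)C)c([C@H]2c3c(O[Si](C)(C)C(C)(C)C)cc(O[Si](C)(C)C(C)(C)C)cc3O[C@H](c3ccc(O[Si](C)(C)C(C)(C)C)c(O[Si](C)(C)C(C)(C)C)c3)[C@@H]2O[Si](C)(C)C(C)(C)C)c1[O-] | intermediate
13 | ortho-hydroxy diaryl carbinol: carbinol carbon bonded to C8 of the terminal unit (3-O-TES, tetra-O-TBS) and to the phloroglucinol ring bearing a free ortho OH, two TBS ethers and the penta-O-TBS-epicatechin-4β-yl group; both carbinol epimers | CC[Si](CC)(CC)O[C@H]1Cc2c(O[Si](C)(C)C(C)(C)C)cc(O[Si](C)(C)C(C)(C)C)c(C(O)c3c(O[Si](C)(C)C(C)(C)C)cc(O[Si](C)(C)C(C)(C)C)c([C@H]5c6c(O[Si](C)(C)C(C)(C)C)cc(O[Si](C)(C)C(C)(C)C)cc6O[C@H](c6ccc(O[Si](C)(C)C(C)(C)C)c(O[Si](C)(C)C(C)(C)C)c6)[C@@H]5O[Si](C)(C)C(C)(C)C)c3O)c2O[C@@H]1c1ccc(O[Si](C)(C)C(C)(C)C)c(O[Si](C)(C)C(C)(C)C)c1 | intermediate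
14 | 3,4-dihydroxybenzaldehyde | O=Cc1ccc(O)c(O)c1 | starting material
15 | 3,4-bis(TBS-oxy)benzaldehyde | O=Cc1ccc(O[Si](C)(C)C(C)(C)C)c(O[Si](C)(C)C(C)(C)C)c1 | intermediate
16 | (E)-2-[3,4-bis(TBS-oxy)phenyl]ethenyl-Bpin | CC1(C)OB(/C=C/c2ccc(O[Si](C)(C)C(C)(C)C)c(O[Si](C)(C)C(C)(C)C)c2)OC1(C)C | intermediate
17 | (E)-2-[3,4-bis(TBS-oxy)phenyl]ethenyl acetate | CC(=O)O/C=C/c1ccc(O[Si](C)(C)C(C)(C)C)c(O[Si](C)(C)C(C)(C)C)c1 | intermediate
18 | (E)-ortho-quinone methide from 13 (exocyclic C4=C4a, carbonyl at C8a, terminal aryl outward) | CC[Si](CC)(CC)O[C@H]1Cc2c(O[Si](C)(C)C(C)(C)C)cc(O[Si](C)(C)C(C)(C)C)c(/C=C3/C(=O)C([C@H]5c6c(O[Si](C)(C)C(C)(C)C)cc(O[Si](C)(C)C(C)(C)C)cc6O[C@H](c6ccc(O[Si](C)(C)C(C)(C)C)c(O[Si](C)(C)C(C)(C)C)c6)[C@@H]5O[Si](C)(C)C(C)(C)C)=C(O[Si](C)(C)C(C)(C)C)C=C3O[Si](C)(C)C(C)(C)C)c2O[C@@H]1c1ccc(O[Si](C)(C)C(C)(C)C)c(O[Si](C)(C)C(C)(C)C)c1 | intermediate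
19 | silylated trimer, middle unit 2,3-trans-3,4-trans (4α) with 3-O-acetyl, terminal unit 3-O-TES, all other oxygens TBS | CC[Si](CC)(CC)O[C@H]1Cc2c(O[Si](C)(C)C(C)(C)C)cc(O[Si](C)(C)C(C)(C)C)c([C@@H]3c4c(O[Si](C)(C)C(C)(C)C)cc(O[Si](C)(C)C(C)(C)C)c([C@H]5c6c(O[Si](C)(C)C(C)(C)C)cc(O[Si](C)(C)C(C)(C)C)cc6O[C@H](c6ccc(O[Si](C)(C)C(C)(C)C)c(O[Si](C)(C)C(C)(C)C)c6)[C@@H]5O[Si](C)(C)C(C)(C)C)c4O[C@H](c4ccc(O[Si](C)(C)C(C)(C)C)c(O[Si](C)(C)C(C)(C)C)c4)[C@H]3OC(C)=O)c2O[C@@H]1c1ccc(O[Si](C)(C)C(C)(C)C)c(O[Si](C)(C)C(C)(C)C)c1 | intermediate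
20 | as 19 with free 3-OH on the middle unit | CC[Si](CC)(CC)O[C@H]1Cc2c(O[Si](C)(C)C(C)(C)C)cc(O[Si](C)(C)C(C)(C)C)c([C@@H]3c4c(O[Si](C)(C)C(C)(C)C)cc(O[Si](C)(C)C(C)(C)C)c([C@H]5c6c(O[Si](C)(C)C(C)(C)C)cc(O[Si](C)(C)C(C)(C)C)cc6O[C@H](c6ccc(O[Si](C)(C)C(C)(C)C)c(O[Si](C)(C)C(C)(C)C)c6)[C@@H]5O[Si](C)(C)C(C)(C)C)c4O[C@H](c4ccc(O[Si](C)(C)C(C)(C)C)c(O[Si](C)(C)C(C)(C)C)c4)[C@H]3O)c2O[C@@H]1c1ccc(O[Si](C)(C)C(C)(C)C)c(O[Si](C)(C)C(C)(C)C)c1 | intermediate
21 | as 19 with 3-O-TBS on the middle unit (terminal unit 3-O-TES) | CC[Si](CC)(CC)O[C@H]1Cc2c(O[Si](C)(C)C(C)(C)C)cc(O[Si](C)(C)C(C)(C)C)c([C@@H]3c4c(O[Si](C)(C)C(C)(C)C)cc(O[Si](C)(C)C(C)(C)C)c([C@H]5c6c(O[Si](C)(C)C(C)(C)C)cc(O[Si](C)(C)C(C)(C)C)cc6O[C@H](c6ccc(O[Si](C)(C)C(C)(C)C)c(O[Si](C)(C)C(C)(C)C)c6)[C@@H]5O[Si](C)(C)C(C)(C)C)c4O[C@H](c4ccc(O[Si](C)(C)C(C)(C)C)c(O[Si](C)(C)C(C)(C)C)c4)[C@H]3O[Si](C)(C)C(C)(C)C)c2O[C@@H]1c1ccc(O[Si](C)(C)C(C)(C)C)c(O[Si](C)(C)C(C)(C)C)c1 | intermediate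
22 | tetradeca-O-TBS trimer with free 3-OH on the terminal unit | O[C@H]1Cc2c(O[Si](C)(C)C(C)(C)C)cc(O[Si](C)(C)C(C)(C)C)c([C@@H]3c4c(O[Si](C)(C)C(C)(C)C)cc(O[Si](C)(C)C(C)(C)C)c([C@H]5c6c(O[Si](C)(C)C(C)(C)C)cc(O[Si](C)(C)C(C)(C)C)cc6O[C@H](c6ccc(O[Si](C)(C)C(C)(C)C)c(O[Si](C)(C)C(C)(C)C)c6)[C@@H]5O[Si](C)(C)C(C)(C)C)c4O[C@H](c4ccc(O[Si](C)(C)C(C)(C)C)c(O[Si](C)(C)C(C)(C)C)c4)[C@H]3O[Si](C)(C)C(C)(C)C)c2O[C@@H]1c1ccc(O[Si](C)(C)C(C)(C)C)c(O[Si](C)(C)C(C)(C)C)c1 | intermediate
23 | methyl 2-methoxybenzoate | COC(=O)c1ccccc1OC | starting material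
24 | methyl 2-methoxycyclohexa-2,5-diene-1-carboxylate | COC(=O)C1C=CCC=C1OC | intermediate
25 | potassium dienolate of 24 | [K+].COC([O-])=C1C=CCC=C1OC | intermediate
26 | racemic methyl 1-hydroxy-2-methoxycyclohexa-2,5-diene-1-carboxylate | COC(=O)C1(O)C=CCC=C1OC | intermediate
27 | methyl (S)-1-hydroxy-2-methoxycyclohexa-2,5-diene-1-carboxylate | COC1=CCC=C[C@@]1(O)C(=O)OC | intermediate
28 | (S)-1-hydroxy-2-methoxycyclohexa-2,5-diene-1-carboxylic acid | COC1=CCC=C[C@@]1(O)C(=O)O | intermediate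
29 | triethylsilyl (S)-2-methoxy-1-(triethylsilyloxy)cyclohexa-2,5-diene-1-carboxylate | COC1=CCC=C[C@@]1(O[Si](CC)(CC)CC)C(=O)O[Si](CC)(CC)CC | intermediate
30 | (S)-2-methoxy-1-(triethylsilyloxy)cyclohexa-2,5-diene-1-carboxylic acid | COC1=CCC=C[C@@]1(O[Si](CC)(CC)CC)C(=O)O | intermediate
31 | tetradeca-O-TBS trimer, terminal O3 esterified by the (S)-2-methoxy-1-(triethylsilyloxy)cyclohexa-2,5-diene-1-carbonyl group | COC1=CCC=C[C@@]1(O[Si](CC)(CC)CC)C(=O)O[C@H]1Cc2c(O[Si](C)(C)C(C)(C)C)cc(O[Si](C)(C)C(C)(C)C)c([C@@H]3c4c(O[Si](C)(C)C(C)(C)C)cc(O[Si](C)(C)C(C)(C)C)c([C@H]5c6c(O[Si](C)(C)C(C)(C)C)cc(O[Si](C)(C)C(C)(C)C)cc6O[C@H](c6ccc(O[Si](C)(C)C(C)(C)C)c(O[Si](C)(C)C(C)(C)C)c6)[C@@H]5O[Si](C)(C)C(C)(C)C)c4O[C@H](c4ccc(O[Si](C)(C)C(C)(C)C)c(O[Si](C)(C)C(C)(C)C)c4)[C@H]3O[Si](C)(C)C(C)(C)C)c2O[C@@H]1c1ccc(O[Si](C)(C)C(C)(C)C)c(O[Si](C)(C)C(C)(C)C)c1 | intermediate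
32 | tetradeca-O-TBS trimer, terminal O3 esterified by the (S)-6-oxo-1-(triethylsilyloxy)cyclohex-2-ene-1-carbonyl group | O=C1CCC=C[C@@]1(O[Si](CC)(CC)CC)C(=O)O[C@H]1Cc2c(O[Si](C)(C)C(C)(C)C)cc(O[Si](C)(C)C(C)(C)C)c([C@@H]3c4c(O[Si](C)(C)C(C)(C)C)cc(O[Si](C)(C)C(C)(C)C)c([C@H]5c6c(O[Si](C)(C)C(C)(C)C)cc(O[Si](C)(C)C(C)(C)C)cc6O[C@H](c6ccc(O[Si](C)(C)C(C)(C)C)c(O[Si](C)(C)C(C)(C)C)c6)[C@@H]5O[Si](C)(C)C(C)(C)C)c4O[C@H](c4ccc(O[Si](C)(C)C(C)(C)C)c(O[Si](C)(C)C(C)(C)C)c4)[C@H]3O[Si](C)(C)C(C)(C)C)c2O[C@@H]1c1ccc(O[Si](C)(C)C(C)(C)C)c(O[Si](C)(C)C(C)(C)C)c1 | intermediate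
33 | CNP0159807.2: epicatechin-(4β→8)-catechin-(4α→8)-catechin, terminal 3-O-[(S)-1-hydroxy-6-oxocyclohex-2-ene-1-carboxylate] | O=C1CCC=C[C@@]1(O)C(=O)O[C@H]1Cc2c(O)cc(O)c([C@@H]3c4c(O)cc(O)c([C@H]5c6c(O)cc(O)cc6O[C@H](c6ccc(O)c(O)c6)[C@@H]5O)c4O[C@H](c4ccc(O)c(O)c4)[C@H]3O)c2O[C@@H]1c1ccc(O)c(O)c1 | target

**Step count and risks**

Total: 22 steps. Longest linear sequence: 12 steps (steps 1, 2, 3, 4, 7, 11, 12, 13, 14, 20, 21, 22).

Most likely to fail:

1. Step 11 (key step, proposed new method). What may go wrong: poor facial selectivity on the quinone methide; reversal of regiochemistry if the enol-ester polarisation wins over the styrene polarisation; loss of the (E) geometry through a long-lived C2 cation or acetoxonium participation; or no quinone methide in a reactive geometry because of strain against the C5 silyl ether. Fallback by known flavan-4-yl Friedel–Crafts chemistry, setting out from 7, 9 and 3 and coming back at 21. Catechin 7 is fully silylated (TBSCl, imidazole, DMAP, DMF, 45 °C) to penta-O-TBS-(+)-catechin F1. F1 is oxidised at C4 (DDQ, 2-ethoxyethanol, CH2Cl2) to its 4-(2-ethoxyethoxy) derivative F2, whose C4 epimers ionise to the same cation. F2 is coupled with an excess of 9 (TMSOTf cat., CH2Cl2, −78 °C), attack at C8 of 9 trans to the C3 silyloxy group giving the catechin-(4α→8)-catechin dimer F3. F3 in excess is then alkylated at its free upper C8 by the cation from 3 (TMSOTf cat., CH2Cl2, −78 °C) to give 21.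

2. Step 7. What may go wrong: migration of silicon from O7 to C8 in the aryllithium before it adds, and slow addition to the hindered, electron-rich phenoxide aldehyde. Fallback through a magnesium reagent, setting out from 9 and 6 and coming back at 13. 9 is iodinated (N-iodosuccinimide, CH2Cl2, −40 °C) to the 8-iodo compound F4. Iodine–magnesium exchange (iPrMgCl·LiCl, THF, −20 → 0 °C) gives an arylmagnesium species that cannot undergo the silyl shift. It is added at 0 °C → rt to 6 held as its magnesium phenoxide chelate (tBuMgCl, 1 equiv), which activates the formyl group, to give 13.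

3. Step 3. What may go wrong: capture of the C4 cation by the formyl-deactivated arene may be too slow, so the cation eliminates or oligomerises and the Lewis acid strips silyl groups. Fallback with the more nucleophilic parent phenol, setting out from 3 and coming back at 5. 3 is coupled with phloroglucinol (5 equiv, Sc(OTf)3 cat., THF–CH2Cl2, −20 °C) to the 2-(penta-O-TBS-epicatechin-4β-yl)phloroglucinol F5. F5 is then mono-formylated at one of its two equivalent free ring positions by magnesium-mediated ortho-formylation (MgCl2, Et3N, paraformaldehyde 1.5 equiv, THF, 60 °C) to give 5.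

Further compounds
F1 | step 11 | 3,5,7,3′,4′-pentakis-O-TBS-(+)-catechin | CC(C)(C)[Si](C)(C)O[C@H]1Cc2c(O[Si](C)(C)C(C)(C)C)cc(O[Si](C)(C)C(C)(C)C)cc2O[C@@H]1c1ccc(O[Si](C)(C)C(C)(C)C)c(O[Si](C)(C)C(C)(C)C)c1
F2 | step 11 | 4-(2-ethoxyethoxy)-penta-O-TBS-catechin (C4 epimers) | CCOCCOC1c2c(O[Si](C)(C)C(C)(C)C)cc(O[Si](C)(C)C(C)(C)C)cc2O[C@H](c2ccc(O[Si](C)(C)C(C)(C)C)c(O[Si](C)(C)C(C)(C)C)c2)[C@H]1O[Si](C)(C)C(C)(C)C
F3 | step 11 | penta-O-TBS-catechin-(4α→8)-(3-O-TES-tetra-O-TBS-catechin) | CC[Si](CC)(CC)O[C@H]1Cc2c(O[Si](C)(C)C(C)(C)C)cc(O[Si](C)(C)C(C)(C)C)c([C@@H]3c4c(O[Si](C)(C)C(C)(C)C)cc(O[Si](C)(C)C(C)(C)C)cc4O[C@H](c4ccc(O[Si](C)(C)C(C)(C)C)c(O[Si](C)(C)C(C)(C)C)c4)[C@H]3O[Si](C)(C)C(C)(C)C)c2O[C@@H]1c1ccc(O[Si](C)(C)C(C)(C)C)c(O[Si](C)(C)C(C)(C)C)c1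
F4 | step 7 | 8-iodo-3-O-TES-5,7,3′,4′-tetrakis-O-TBS-(+)-catechin | CC[Si](CC)(CC)O[C@H]1Cc2c(O[Si](C)(C)C(C)(C)C)cc(O[Si](C)(C)C(C)(C)C)c(I)c2O[C@@H]1c1ccc(O[Si](C)(C)C(C)(C)C)c(O[Si](C)(C)C(C)(C)C)c1
F5 | step 3 | 2-(penta-O-TBS-epicatechin-4β-yl)benzene-1,3,5-triol | Oc1cc(O)c([C@H]2c3c(O[Si](C)(C)C(C)(C)C)cc(O[Si](C)(C)C(C)(C)C)cc3O[C@H](c3ccc(O[Si](C)(C)C(C)(C)C)c(O[Si](C)(C)C(C)(C)C)c3)[C@@H]2O[Si](C)(C)C(C)(C)C)c(O)c1
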